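The bond set that carries the route opens terminal ring H (the 2,4,6-trihydroxyphenyl ether) across C2–C3 and C5–C6. Its ether carbon C1 lies between the hydroxylated carbons C2 and C6, so C6–C1–C2 is a 2-aryloxymalonate and C3–C4–C5 an acetonedicarboxylate. One alkoxide-driven double Claisen (3+3) condensation should forge both C–C bonds, close ring H and deliver its three free hydroxyls, leaving two esters that are later lost as CO2. The precursor is the diethyl malonate ether of the heptamer A–G phenol with seventeen benzyl ethers. The heptamer is grown by three copper couplings of one iodinated two-ring aldehyde, each followed by Baeyer–Villiger unmasking of the next phenol.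

Key step: step 13

Remarks on the chemistry:
- The seventeen spectator hydroxyls are carried as benzyl ethers, not methyl ethers, so the last step is a neutral hydrogenolysis instead of a seventeen-fold Lewis acid demethylation of an air-sensitive polyphenol. This costs three short monomer steps.
- Compounds 1 and 9 are assumed to be catalogue compounds.
- The aldehyde-to-phenol steps are Baeyer–Villiger oxidations (no free ortho or para hydroxyl is present, so they are not Dakin reactions in the strict sense).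
- The ring H diester and the heptamer malonate connectivity were checked atom by atom against the target and need no correction.
- Rings are lettered A (3,5-dioxygenated end) to H. In every oligomer, rings B, D and F are 3,4,5-tris(benzyloxy)benzene-1,2-diyl units: the C2 oxygen goes to the preceding ring and the C1 oxygen to the following ring. Rings C, E and G are 2,6-bis(benzyloxy)-1,4-phenylene units: the C1 oxygen comes from the preceding ring and C4 carries the chain-end group or the oxygen to the following ring.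

Step 1
Reactants: 1 3,4,5-tris(benzyloxy)benzaldehyde
Product: 3 3,4,5-tris(benzyloxy)phenol, via 3,4,5-tris(benzyloxy)phenyl formate 2 (not isolated)
Conditions: mCPBA, CH2Cl2, 0 °C to rt; then K2CO3 (cat.), MeOH, rt
Reagents that add atoms: mCPBA, OOC(=O)c1cccc(Cl)c1
Why: Baeyer–Villiger oxidation of an electron-rich benzaldehyde, in which the trialkoxyaryl group migrates in the peroxy hemiacetal adduct in preference to hydride, and the aryl formate is then transesterified by methanol to release the phenol.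

Step 2
Reactants: 4 4-fluoro-3,5-dimethoxybenzaldehyde
Product: 5 4-fluoro-3,5-dihydroxybenzaldehyde
Conditions: BBr3, CH2Cl2, −78 °C to rt; then H2O
Reagents that add atoms: none
Why: Lewis acid ether cleavage, in which BBr3 coordinates each methoxy oxygen and bromide removes the methyl group by SN2, while the aryl fluoride is inert and the aldehyde is restored on aqueous work-up.

Step 3
Reactants: 5 4-fluoro-3,5-dihydroxybenzaldehyde
Product: 6 3,5-bis(benzyloxy)-4-fluorobenzaldehyde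
Conditions: BnBr, K2CO3, DMF, rt
Reagents that add atoms: benzyl bromide, BrCc1ccccc1
Why: Williamson ether synthesis on both phenoxides at room temperature, well below the temperature at which the formyl-activated fluoride would be displaced.

Step 4
Reactants: 3 3,4,5-tris(benzyloxy)phenol; 6 3,5-bis(benzyloxy)-4-fluorobenzaldehyde
Product: 7 3,5-bis(benzyloxy)-4-[3,4,5-tris(benzyloxy)phenoxy]benzaldehyde
Conditions: K2CO3, DMF, 120 °C
Reagents that add atoms: none
Why: Nucleophilic aromatic substitution by addition–elimination, in which the para-formyl group stabilises the anionic adduct, fluoride is the preferred leaving group and the phenoxide of 3 has no ortho substituent.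

Step 5
Reactants: 7 3,5-bis(benzyloxy)-4-[3,4,5-tris(benzyloxy)phenoxy]benzaldehyde
Product: 8 3,5-bis(benzyloxy)-4-[3,4,5-tris(benzyloxy)-2-iodophenoxy]benzaldehyde
Conditions: NIS (1.0 equiv), TFA (cat.), MeCN, 0 °C to rt
Reagents that add atoms: N-iodosuccinimide, O=C1CCC(=O)N1I
Why: Electrophilic aromatic iodination of the tetra-oxygenated ring, which is far more electron-rich than the formyl-bearing ring or the benzyl phenyls; its two open positions are equivalent and one equivalent of reagent should stop at the monoiodide.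

Step 6
Reactants: 9 3,5-bis(benzyloxy)phenol; 8 3,5-bis(benzyloxy)-4-[3,4,5-tris(benzyloxy)-2-iodophenoxy]benzaldehyde
Product: 10 trimer aldehyde A–B–C
Conditions: CuI (cat.), picolinic acid (cat.), K3PO4, DMSO, 90 °C, Ar
Reagents that add atoms: none
Why: Ullmann diaryl ether condensation, in which the picolinate-ligated copper phenoxide inserts into the C–I bond and reductive elimination forms the hindered C–O bond; the phenol is unhindered and the aldehyde has no enolisable hydrogen.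

Step 7
Reactants: 10 trimer aldehyde A–B–C
Product: 12 trimer phenol A–B–C, via trimer formate 11 (not isolated)
Conditions: mCPBA, CH2Cl2, 0 °C to rt; then K2CO3 (cat.), MeOH–THF, rt
Reagents that add atoms: mCPBA, OOC(=O)c1cccc(Cl)c1
Why: Baeyer–Villiger oxidation as in step 1, with migration of the 4-aryloxy-3,5-dialkoxyphenyl group; aldehyde oxidation should be much faster than peracid attack on the ether-rich rings, and methanolysis uncovers the ring C hydroxyl.

Step 8
Reactants: 12 trimer phenol A–B–C; 8 3,5-bis(benzyloxy)-4-[3,4,5-tris(benzyloxy)-2-iodophenoxy]benzaldehyde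
Product: 13 pentamer aldehyde A–E
Conditions: CuI (cat.), picolinic acid (cat.), K3PO4, DMSO, 90 °C, Ar
Reagents that add atoms: none
Why: Second Ullmann condensation with the same building block; the ring C hydroxyl has two ortho hydrogens and should react as the phenol did in step 6.

Step 9
Reactants: 13 pentamer aldehyde A–E
Product: 15 pentamer phenol A–E, via pentamer formate 14 (not isolated)
Conditions: mCPBA, CH2Cl2, 0 °C to rt; then K2CO3 (cat.), MeOH–THF, rt
Reagents that add atoms: mCPBA, OOC(=O)c1cccc(Cl)c1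
Why: Baeyer–Villiger oxidation and formate methanolysis as in step 7, uncovering the ring E hydroxyl.

Step 10
Reactants: 15 pentamer phenol A–E; 8 3,5-bis(benzyloxy)-4-[3,4,5-tris(benzyloxy)-2-iodophenoxy]benzaldehyde
Product: 16 heptamer aldehyde A–G
Conditions: CuI (cat.), picolinic acid (cat.), K3PO4, DMSO, 90–100 °C, Ar
Reagents that add atoms: none
Why: Third Ullmann condensation of the same type; the local environment of both reacting centres is identical to that in steps 6 and 8.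

Step 11
Reactants: 16 heptamer aldehyde A–G
Product: 18 heptamer phenol A–G, via heptamer formate 17 (not isolated)
Conditions: mCPBA, CH2Cl2, 0 °C to rt; then K2CO3 (cat.), MeOH–THF, rt
Reagents that add atoms: mCPBA, OOC(=O)c1cccc(Cl)c1
Why: Baeyer–Villiger oxidation and formate methanolysis as in step 7, uncovering the ring G hydroxyl that will carry ring H.

Step 12
Reactants: 18 heptamer phenol A–G; 19 diethyl chloromalonate
Product: 20 diethyl 2-(heptamer A–G oxy)malonate (per-O-benzyl)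
Conditions: K2CO3, DMF, 40 °C
Reagents that add atoms: none
Why: Williamson O-alkylation (SN2) of the ring G phenoxide at the sp3 carbon of the malonate, which makes the doubly flanked ether bond of future ring H before that ring exists; the chloro ester is chosen because bromomalonates tend to transfer halogen to electron-rich phenoxides.

Step 13
Reactants: 20 diethyl 2-(heptamer A–G oxy)malonate (per-O-benzyl); 21 diethyl 1,3-acetonedicarboxylate
Product: 23 octamer ring H diester, via open-chain Claisen adduct 22 (not isolated)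
Conditions: 21 (3 equiv), NaOEt (6 equiv), EtOH–toluene, distil off EtOH, then diglyme–toluene, 120 °C; aq. HCl work-up
Reagents that add atoms: none
Why: The sodium enolate of 21 attacks one ester carbonyl of 20 in an intermolecular Claisen condensation to give adduct 22, whose second methylene carbanion closes on the remaining malonate ester in a 6-exo-trig Dieckmann condensation; triple enolisation, which uses the single malonate hydrogen at C1, then gives aromatic ring H with the C2–C3 and C5–C6 bonds formed. The closest known reaction is the classical sodium alkoxide condensation of malonic esters with acetonedicarboxylic esters to phloroglucinoldicarboxylates, applied here to a malonate carrying an aryloxy group on its central carbon. No stereocentre is formed. The step needs C- rather than O-acylation and cross- rather than self-condensation: all acyl transfers are reversible under ethoxide, so enol esters and pyranones are reopened, the tertiary carbanion of 20 can add to the ketone of 21 only reversibly, and the phenoxide salt of 23 is the thermodynamic sink once ethanol is distilled out; the excess of 21 covers its own self-condensation to an orcinol tricarboxylate.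

Step 14
Reactants: 23 octamer ring H diester
Product: 25 benzyl-protected octamer with free ring H triol, via octamer diacid 24 (not isolated)
Conditions: aq. NaOH, 1,4-dioxane–EtOH, 90 °C, Ar; then HCl to pH 2, 60 °C
Reagents that add atoms: none
Why: Saponification of the two esters followed by decarboxylation of the 2,4,6-trihydroxyisophthalic acid, which loses CO2 readily through its keto tautomers in the manner of a β-keto acid; benzyl and diaryl ethers are stable to hot alkali and dilute acid, and oxygen is excluded to protect the ring H phenoxide.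

Step 15
Reactants: 25 benzyl-protected octamer with free ring H triol
Product: 26 CNP0319661.0 (target)
Conditions: H2 (1 atm), 10% Pd/C, THF–MeOH, rt; filtration and evaporation under Ar
Reagents that add atoms: none
Why: Catalytic hydrogenolysis of the seventeen benzyl ethers under neutral conditions; diaryl ethers and phenolic rings are not reduced over Pd/C at ambient pressure, and the air-sensitive polyphenol should be obtained without aqueous work-up.

Compound list

1 | 3,4,5-tris(benzyloxy)benzaldehyde | O=Cc1cc(OCc2ccccc2)c(OCc2ccccc2)c(OCc2ccccc2)c1 | starting material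
2 | 3,4,5-tris(benzyloxy)phenyl formate | O=COc1cc(OCc2ccccc2)c(OCc2ccccc2)c(OCc2ccccc2)c1 | intermediate
3 | 3,4,5-tris(benzyloxy)phenol | Oc1cc(OCc2ccccc2)c(OCc2ccccc2)c(OCc2ccccc2)c1 | intermediate
4 | 4-fluoro-3,5-dimethoxybenzaldehyde | COc1cc(C=O)cc(OC)c1F | starting material
5 | 4-fluoro-3,5-dihydroxybenzaldehyde | O=Cc1cc(O)c(F)c(O)c1 | intermediate
6 | 3,5-bis(benzyloxy)-4-fluorobenzaldehyde | O=Cc1cc(OCc2ccccc2)c(F)c(OCc2ccccc2)c1 | intermediate
7 | 3,5-bis(benzyloxy)-4-[3,4,5-tris(benzyloxy)phenoxy]benzaldehyde | c1c(OCc2ccccc2)c(OCc2ccccc2)c(OCc2ccccc2)cc1Oc1c(OCc2ccccc2)cc(cc1OCc2ccccc2)C=O | intermediate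
8 | 3,5-bis(benzyloxy)-4-[3,4,5-tris(benzyloxy)-2-iodophenoxy]benzaldehyde | Ic1c(OCc2ccccc2)c(OCc2ccccc2)c(OCc2ccccc2)cc1Oc1c(OCc2ccccc2)cc(cc1OCc2ccccc2)C=O | intermediate
9 | 3,5-bis(benzyloxy)phenol | Oc1cc(OCc2ccccc2)cc(OCc2ccccc2)c1 | starting material
10 | trimer aldehyde A–B–C: 3,5-bis(benzyloxy)-4-{3,4,5-tris(benzyloxy)-2-[3,5-bis(benzyloxy)phenoxy]phenoxy}benzaldehyde | c1c(OCc2ccccc2)cc(OCc2ccccc2)cc1Oc1c(OCc2ccccc2)c(OCc2ccccc2)c(OCc2ccccc2)cc1Oc1c(OCc2ccccc2)cc(cc1OCc2ccccc2)C=O | intermediate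
11 | trimer formate: formate ester of phenol 12 | c1c(OCc2ccccc2)cc(OCc2ccccc2)cc1Oc1c(OCc2ccccc2)c(OCc2ccccc2)c(OCc2ccccc2)cc1Oc1c(OCc2ccccc2)cc(cc1OCc2ccccc2)OC=O | intermediate
12 | trimer phenol A–B–C: 3,5-bis(benzyloxy)-4-{3,4,5-tris(benzyloxy)-2-[3,5-bis(benzyloxy)phenoxy]phenoxy}phenol | c1c(OCc2ccccc2)cc(OCc2ccccc2)cc1Oc1c(OCc2ccccc2)c(OCc2ccccc2)c(OCc2ccccc2)cc1Oc1c(OCc2ccccc2)cc(cc1OCc2ccccc2)O | intermediate
13 | pentamer aldehyde A–E: twelve benzyl ethers, CHO at C4 of ring E | c1c(OCc2ccccc2)cc(OCc2ccccc2)cc1Oc1c(OCc2ccccc2)c(OCc2ccccc2)c(OCc2ccccc2)cc1Oc1c(OCc2ccccc2)cc(cc1OCc2ccccc2)Oc1c(OCc2ccccc2)c(OCc2ccccc2)c(OCc2ccccc2)cc1Oc1c(OCc2ccccc2)cc(cc1OCc2ccccc2)C=O | intermediate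
14 | pentamer formate: formate ester of phenol 15 | c1c(OCc2ccccc2)cc(OCc2ccccc2)cc1Oc1c(OCc2ccccc2)c(OCc2ccccc2)c(OCc2ccccc2)cc1Oc1c(OCc2ccccc2)cc(cc1OCc2ccccc2)Oc1c(OCc2ccccc2)c(OCc2ccccc2)c(OCc2ccccc2)cc1Oc1c(OCc2ccccc2)cc(cc1OCc2ccccc2)OC=O | intermediate
15 | pentamer phenol A–E: twelve benzyl ethers, OH at C4 of ring E | c1c(OCc2ccccc2)cc(OCc2ccccc2)cc1Oc1c(OCc2ccccc2)c(OCc2ccccc2)c(OCc2ccccc2)cc1Oc1c(OCc2ccccc2)cc(cc1OCc2ccccc2)Oc1c(OCc2ccccc2)c(OCc2ccccc2)c(OCc2ccccc2)cc1Oc1c(OCc2ccccc2)cc(cc1OCc2ccccc2)O | intermediate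
16 | heptamer aldehyde A–G: seventeen benzyl ethers, CHO at C4 of ring G | c1c(OCc2ccccc2)cc(OCc2ccccc2)cc1Oc1c(OCc2ccccc2)c(OCc2ccccc2)c(OCc2ccccc2)cc1Oc1c(OCc2ccccc2)cc(cc1OCc2ccccc2)Oc1c(OCc2ccccc2)c(OCc2ccccc2)c(OCc2ccccc2)cc1Oc1c(OCc2ccccc2)cc(cc1OCc2ccccc2)Oc1c(OCc2ccccc2)c(OCc2ccccc2)c(OCc2ccccc2)cc1Oc1c(OCc2ccccc2)cc(cc1OCc2ccccc2)C=O | intermediate
17 | heptamer formate: formate ester of phenol 18 | c1c(OCc2ccccc2)cc(OCc2ccccc2)cc1Oc1c(OCc2ccccc2)c(OCc2ccccc2)c(OCc2ccccc2)cc1Oc1c(OCc2ccccc2)cc(cc1OCc2ccccc2)Oc1c(OCc2ccccc2)c(OCc2ccccc2)c(OCc2ccccc2)cc1Oc1c(OCc2ccccc2)cc(cc1OCc2ccccc2)Oc1c(OCc2ccccc2)c(OCc2ccccc2)c(OCc2ccccc2)cc1Oc1c(OCc2ccccc2)cc(cc1OCc2ccccc2)OC=O | intermediate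
18 | heptamer phenol A–G: seventeen benzyl ethers, OH at C4 of ring G | c1c(OCc2ccccc2)cc(OCc2ccccc2)cc1Oc1c(OCc2ccccc2)c(OCc2ccccc2)c(OCc2ccccc2)cc1Oc1c(OCc2ccccc2)cc(cc1OCc2ccccc2)Oc1c(OCc2ccccc2)c(OCc2ccccc2)c(OCc2ccccc2)cc1Oc1c(OCc2ccccc2)cc(cc1OCc2ccccc2)Oc1c(OCc2ccccc2)c(OCc2ccccc2)c(OCc2ccccc2)cc1Oc1c(OCc2ccccc2)cc(cc1OCc2ccccc2)O | intermediate
19 | diethyl chloromalonate | CCOC(=O)C(Cl)C(=O)OCC | starting material
20 | diethyl 2-(heptamer A–G oxy)malonate, per-O-benzyl: ring G oxygen bonded to the malonate CH | c1c(OCc2ccccc2)cc(OCc2ccccc2)cc1Oc1c(OCc2ccccc2)c(OCc2ccccc2)c(OCc2ccccc2)cc1Oc1c(OCc2ccccc2)cc(cc1OCc2ccccc2)Oc1c(OCc2ccccc2)c(OCc2ccccc2)c(OCc2ccccc2)cc1Oc1c(OCc2ccccc2)cc(cc1OCc2ccccc2)Oc1c(OCc2ccccc2)c(OCc2ccccc2)c(OCc2ccccc2)cc1Oc1c(OCc2ccccc2)cc(cc1OCc2ccccc2)OC(C(=O)OCC)C(=O)OCC | intermediate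
21 | diethyl 1,3-acetonedicarboxylate | CCOC(=O)CC(=O)CC(=O)OCC | starting material
22 | open-chain Claisen adduct: triethyl 1-(heptamer A–G oxy)-2,4-dioxopentane-1,3,5-tricarboxylate (two labile centres, mixture of tautomers) | c1c(OCc2ccccc2)cc(OCc2ccccc2)cc1Oc1c(OCc2ccccc2)c(OCc2ccccc2)c(OCc2ccccc2)cc1Oc1c(OCc2ccccc2)cc(cc1OCc2ccccc2)Oc1c(OCc2ccccc2)c(OCc2ccccc2)c(OCc2ccccc2)cc1Oc1c(OCc2ccccc2)cc(cc1OCc2ccccc2)Oc1c(OCc2ccccc2)c(OCc2ccccc2)c(OCc2ccccc2)cc1Oc1c(OCc2ccccc2)cc(cc1OCc2ccccc2)OC(C(=O)OCC)C(=O)C(C(=O)OCC)C(=O)CC(=O)OCC | intermediate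
23 | octamer ring H diester: ring H is diethyl 2,4,6-trihydroxy-5-(heptamer A–G oxy)isophthalate; seventeen benzyl ethers | c1c(OCc2ccccc2)cc(OCc2ccccc2)cc1Oc1c(OCc2ccccc2)c(OCc2ccccc2)c(OCc2ccccc2)cc1Oc1c(OCc2ccccc2)cc(cc1OCc2ccccc2)Oc1c(OCc2ccccc2)c(OCc2ccccc2)c(OCc2ccccc2)cc1Oc1c(OCc2ccccc2)cc(cc1OCc2ccccc2)Oc1c(OCc2ccccc2)c(OCc2ccccc2)c(OCc2ccccc2)cc1Oc1c(OCc2ccccc2)cc(cc1OCc2ccccc2)Oc1c(O)c(C(=O)OCC)c(O)c(C(=O)OCC)c1O | intermediate
24 | octamer diacid: ring H is 2,4,6-trihydroxy-5-(heptamer A–G oxy)isophthalic acid; seventeen benzyl ethers | c1c(OCc2ccccc2)cc(OCc2ccccc2)cc1Oc1c(OCc2ccccc2)c(OCc2ccccc2)c(OCc2ccccc2)cc1Oc1c(OCc2ccccc2)cc(cc1OCc2ccccc2)Oc1c(OCc2ccccc2)c(OCc2ccccc2)c(OCc2ccccc2)cc1Oc1c(OCc2ccccc2)cc(cc1OCc2ccccc2)Oc1c(OCc2ccccc2)c(OCc2ccccc2)c(OCc2ccccc2)cc1Oc1c(OCc2ccccc2)cc(cc1OCc2ccccc2)Oc1c(O)c(C(=O)O)c(O)c(C(=O)O)c1O | intermediate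
25 | benzyl-protected octamer with free ring H triol: ring H is 2,4,6-trihydroxyphenyl; seventeen benzyl ethers on rings A–G | c1c(OCc2ccccc2)cc(OCc2ccccc2)cc1Oc1c(OCc2ccccc2)c(OCc2ccccc2)c(OCc2ccccc2)cc1Oc1c(OCc2ccccc2)cc(cc1OCc2ccccc2)Oc1c(OCc2ccccc2)c(OCc2ccccc2)c(OCc2ccccc2)cc1Oc1c(OCc2ccccc2)cc(cc1OCc2ccccc2)Oc1c(OCc2ccccc2)c(OCc2ccccc2)c(OCc2ccccc2)cc1Oc1c(OCc2ccccc2)cc(cc1OCc2ccccc2)Oc1c(O)cc(O)cc1O | intermediate
26 | CNP0319661.0: octamer A–H with twenty free hydroxyls | Oc1cc(O)cc(Oc2c(Oc3c(O)cc(Oc4c(Oc5c(O)cc(Oc6c(Oc7c(O)cc(Oc8c(O)cc(O)cc8O)cc7O)cc(O)c(O)c6O)cc5O)cc(O)c(O)c4O)cc3O)cc(O)c(O)c2O)c1 | target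

Total step count: 15. Longest linear sequence: 14 steps (steps 2 to 15, from compound 4).

Steps most likely to fail

Step 13 (ring H benzannulation). Self-condensation of the acetonedicarboxylate may outrun cross-acylation of the hindered and largely enolised aryloxymalonate, and O-acylation may drain material into pyranones that do not reopen fast enough. The fallback gives up the ring construction and attaches ring H as a preformed arene. Setting out from heptamer phenol 18, fluoride displacement on 6 (K2CO3, DMF, 120 °C) should give octamer aldehyde F1. Baeyer–Villiger oxidation (mCPBA, CH2Cl2) followed by K2CO3/MeOH should lead through octamer formate F2 to octamer phenol F3, whose ring H is a 2,6-bis(benzyloxy)-4-hydroxyphenyl ether. Hydrogenolysis of its nineteen benzyl ethers under the conditions of step 15 comes back to the route at target 26.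

Step 10 (third copper coupling, largest substrates). Oxidative addition at the iodide flanked by two ortho oxygens may be slow, so that reductive loss of iodine and slow degradation of the aldehyde compete. The fallback builds the same ether with a formyl-activated halide, one ring at a time. Bromination of 1 (NBS, MeCN) should give 2-bromo-3,4,5-tris(benzyloxy)benzaldehyde F4, whose C–Br bond is activated by the ortho formyl group for both copper insertion and addition–elimination. Setting out from pentamer phenol 15, coupling with it (CuI, picolinic acid, K3PO4, DMSO, 90 °C) should give hexamer aldehyde F5. mCPBA then K2CO3/MeOH should lead through hexamer formate F6 to hexamer phenol F7. Its ring F hydroxyl then displaces fluoride from 6 (K2CO3, DMF, 120 °C), which returns to the route at heptamer aldehyde 16.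

Step 14 (ester removal). Hydrolysis of the two hydrogen-bonded, phenoxide-flanked esters may stall, and the ring H trianion may be oxidised by traces of air in hot alkali. The fallback reverses the order and uses acid on the unprotected material. Setting out from diester 23, hydrogenolysis (H2, 10% Pd/C, THF–MeOH) should give polyphenol diester F8. Heating in degassed dilute aqueous HCl (90 °C, Ar) should hydrolyse the esters through the C-protonated keto tautomers to polyphenol diacid F9, which decarboxylates in the same pot and returns to the route at target 26.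

Further compounds

F1 | step 13 | octamer aldehyde: heptamer phenol 18 O-arylated by 6, ring H is 2,6-bis(benzyloxy)-4-formylphenyl | c1c(OCc2ccccc2)cc(OCc2ccccc2)cc1Oc1c(OCc2ccccc2)c(OCc2ccccc2)c(OCc2ccccc2)cc1Oc1c(OCc2ccccc2)cc(cc1OCc2ccccc2)Oc1c(OCc2ccccc2)c(OCc2ccccc2)c(OCc2ccccc2)cc1Oc1c(OCc2ccccc2)cc(cc1OCc2ccccc2)Oc1c(OCc2ccccc2)c(OCc2ccccc2)c(OCc2ccccc2)cc1Oc1c(OCc2ccccc2)cc(cc1OCc2ccccc2)Oc1c(OCc2ccccc2)cc(cc1OCc2ccccc2)C=O
F2 | step 13 | octamer formate: formate ester of F3 | c1c(OCc2ccccc2)cc(OCc2ccccc2)cc1Oc1c(OCc2ccccc2)c(OCc2ccccc2)c(OCc2ccccc2)cc1Oc1c(OCc2ccccc2)cc(cc1OCc2ccccc2)Oc1c(OCc2ccccc2)c(OCc2ccccc2)c(OCc2ccccc2)cc1Oc1c(OCc2ccccc2)cc(cc1OCc2ccccc2)Oc1c(OCc2ccccc2)c(OCc2ccccc2)c(OCc2ccccc2)cc1Oc1c(OCc2ccccc2)cc(cc1OCc2ccccc2)Oc1c(OCc2ccccc2)cc(cc1OCc2ccccc2)OC=O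
F3 | step 13 | octamer phenol: ring H is 2,6-bis(benzyloxy)-4-hydroxyphenyl, nineteen benzyl ethers | c1c(OCc2ccccc2)cc(OCc2ccccc2)cc1Oc1c(OCc2ccccc2)c(OCc2ccccc2)c(OCc2ccccc2)cc1Oc1c(OCc2ccccc2)cc(cc1OCc2ccccc2)Oc1c(OCc2ccccc2)c(OCc2ccccc2)c(OCc2ccccc2)cc1Oc1c(OCc2ccccc2)cc(cc1OCc2ccccc2)Oc1c(OCc2ccccc2)c(OCc2ccccc2)c(OCc2ccccc2)cc1Oc1c(OCc2ccccc2)cc(cc1OCc2ccccc2)Oc1c(OCc2ccccc2)cc(cc1OCc2ccccc2)O
F4 | step 10 | 2-bromo-3,4,5-tris(benzyloxy)benzaldehyde | O=Cc1cc(OCc2ccccc2)c(OCc2ccccc2)c(OCc2ccccc2)c1Br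
F5 | step 10 | hexamer aldehyde A–F: ring F is 3,4,5-tris(benzyloxy)-2-(pentamer oxy)benzaldehyde | c1c(OCc2ccccc2)cc(OCc2ccccc2)cc1Oc1c(OCc2ccccc2)c(OCc2ccccc2)c(OCc2ccccc2)cc1Oc1c(OCc2ccccc2)cc(cc1OCc2ccccc2)Oc1c(OCc2ccccc2)c(OCc2ccccc2)c(OCc2ccccc2)cc1Oc1c(OCc2ccccc2)cc(cc1OCc2ccccc2)Oc1c(OCc2ccccc2)c(OCc2ccccc2)c(OCc2ccccc2)cc1C=O
F6 | step 10 | hexamer formate: formate ester of F7 | c1c(OCc2ccccc2)cc(OCc2ccccc2)cc1Oc1c(OCc2ccccc2)c(OCc2ccccc2)c(OCc2ccccc2)cc1Oc1c(OCc2ccccc2)cc(cc1OCc2ccccc2)Oc1c(OCc2ccccc2)c(OCc2ccccc2)c(OCc2ccccc2)cc1Oc1c(OCc2ccccc2)cc(cc1OCc2ccccc2)Oc1c(OCc2ccccc2)c(OCc2ccccc2)c(OCc2ccccc2)cc1OC=O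
F7 | step 10 | hexamer phenol A–F: ring F is 3,4,5-tris(benzyloxy)-2-(pentamer oxy)phenol | c1c(OCc2ccccc2)cc(OCc2ccccc2)cc1Oc1c(OCc2ccccc2)c(OCc2ccccc2)c(OCc2ccccc2)cc1Oc1c(OCc2ccccc2)cc(cc1OCc2ccccc2)Oc1c(OCc2ccccc2)c(OCc2ccccc2)c(OCc2ccccc2)cc1Oc1c(OCc2ccccc2)cc(cc1OCc2ccccc2)Oc1c(OCc2ccccc2)c(OCc2ccccc2)c(OCc2ccccc2)cc1O
F8 | step 14 | polyphenol diester: target carrying two ethyl ester groups at C3 and C5 of ring H | c1c(O)cc(O)cc1Oc1c(O)c(O)c(O)cc1Oc1c(O)cc(cc1O)Oc1c(O)c(O)c(O)cc1Oc1c(O)cc(cc1O)Oc1c(O)c(O)c(O)cc1Oc1c(O)cc(cc1O)Oc1c(O)c(C(=O)OCC)c(O)c(C(=O)OCC)c1O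
F9 | step 14 | polyphenol diacid: target carrying two carboxyl groups at C3 and C5 of ring H | c1c(O)cc(O)cc1Oc1c(O)c(O)c(O)cc1Oc1c(O)cc(cc1O)Oc1c(O)c(O)c(O)cc1Oc1c(O)cc(cc1O)Oc1c(O)c(O)c(O)cc1Oc1c(O)cc(cc1O)Oc1c(O)c(C(=O)O)c(O)c(C(=O)O)c1O
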